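**Assumption:** (R)-but-3-en-2-ol (≥98% ee) and 2,3-O-isopropylidene-D-erythronolactone are treated as inexpensive commercial chiral building blocks. The route has not been run; selectivities are expectations, not measured values.

## Retrosynthetic overview

1. Target ⇐ ester reduction and acid removal of acetonide/TBS from the protected bicycle 17.
2. Cyclohexene ring (C1'=C2') ⇐ ring-closing metathesis of diene 16; this ring is formed last.
3. Dihydrobenzofuran ring (O1–C2) ⇐ Pd π-allyl etherification of 15, trans to C3; this ring is formed first.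
4. C2–C1' ⇐ Ni/Cr coupling of lactol 7 with vinyl bromide 13; 13 carries C3'/C4' from D-erythronolactone acetonide.
5. C3–C3a (key bond) ⇐ aromatic Claisen [3,3] rearrangement of aryl ether 5, with 1,3-chirality transfer from the (R)-but-3-en-2-ol stereocentre.

## Route

**Step 1**
Reactants: 1, methyl 3-(4-hydroxy-3-methoxyphenyl)propanoate; 2, (R)-but-3-en-2-ol
Product: 3, methyl 3-{4-[(2S)-but-3-en-2-yloxy]-3-methoxyphenyl}propanoate
Conditions: PPh3, DIAD, THF, 0 °C → rt
Reagents that add atoms: none beyond the listed reactants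
Why: Mitsunobu etherification of the phenol proceeds by SN2 with clean inversion (R → S); any SN2' crotyl ether is achiral and removed by chromatography.

**Step 2**
Reactants: 3; 4, allyl tert-butyldimethylsilyl ether (3 equiv)
Product: 5, methyl 3-{4-[(2S,3E)-5-(tert-butyldimethylsilyloxy)pent-3-en-2-yl]oxy-3-methoxyphenyl}propanoate
Conditions: Grubbs II (5 mol %), CH2Cl2, 40 °C
Reagents that add atoms: none beyond 4
Why: Olefin cross-metathesis of the allylic-branched terminal alkene is E-selective and leaves the stereocentre untouched; the minor Z isomer must be removed because it would give the opposite C3 configuration in step 3.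

**Step 3 (key step)**
Reactants: 5
Product: 6, methyl 3-{3-[(2R,3E)-1-(tert-butyldimethylsilyloxy)pent-3-en-2-yl]-4-hydroxy-5-methoxyphenyl}propanoate
Conditions: PhNEt2, 185 °C, sealed tube
Reagents that add atoms: none
Why: Aromatic Claisen rearrangement to the only free ortho position through a chair transition state with the methyl equatorial; suprafacial 1,3-chirality transfer from the (S)-ether carbon sets the future C3 as R and gives the E-propenyl group.

**Step 4**
Reactants: 6
Product: 7, methyl 3-[(3R)-3-(tert-butyldimethylsilyloxymethyl)-2-hydroxy-7-methoxy-2,3-dihydro-1-benzofuran-5-yl]propanoate (lactol, C2 anomers)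
Conditions: O3, CH2Cl2/MeOH, −78 °C (Sudan III end point); then Me2S
Reagents that add atoms: ozone, [O-][O+]=O
Why: Ozonolysis cleaves the propenyl group (losing acetaldehyde); the α-aryl aldehyde is trapped at once by the phenol as the five-membered lactol, which protects C3 from epimerisation and β-elimination.

**Step 5**
Reactants: 8, 2,3-O-isopropylidene-D-erythronolactone
Product: 9, 2,3-O-isopropylidene-D-erythrose (lactol)
Conditions: DIBAL-H, CH2Cl2, −78 °C
Reagents that add atoms: none
Why: Partial reduction of the γ-lactone stops at the lactol; both stereocentres are bought and untouched.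

**Step 6**
Reactants: 9
Product: 10, [(4R,5S)-2,2-dimethyl-5-vinyl-1,3-dioxolan-4-yl]methanol
Conditions: Ph3PCH3Br, KOtBu, THF, 0 °C → rt
Reagents that add atoms: methyltriphenylphosphonium bromide, C[P+](c1ccccc1)(c1ccccc1)c1ccccc1.[Br-]
Why: Wittig methylenation of the open-chain aldehyde turns the lactol carbon into the vinyl CH that becomes C2' and frees the primary alcohol (future C5').

**Step 7**
Reactants: 10
Product: 11, (4S,5S)-4-(iodomethyl)-2,2-dimethyl-5-vinyl-1,3-dioxolane
Conditions: I2, PPh3, imidazole, CH2Cl2, 0 °C → rt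
Reagents that add atoms: iodine, II
Why: Appel-type iodination of the primary alcohol; no stereocentre is involved.

**Step 8**
Reactants: 11; 12, 2,3-dibromopropene (5 equiv)
Product: 13, (4R,5S)-4-(3-bromobut-3-en-1-yl)-2,2-dimethyl-5-vinyl-1,3-dioxolane
Conditions: (Bu3Sn)2, hν (sun lamp), PhH, 80 °C
Reagents that add atoms: none beyond 12
Why: Ditin-mediated radical allylation: the primary alkyl radical adds to the CH2 terminus of 12 and expels Br•, forming C5'–C6'. A radical (unlike an anion) does not eliminate the β-alkoxy group, and no 5-exo cyclisation path is available.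

**Step 9**
Reactants: 7; 13
Product: 14, methyl 3-{3-[(2R)-1-(tert-butyldimethylsilyloxy)-6-[(4R,5S)-2,2-dimethyl-5-vinyl-1,3-dioxolan-4-yl]-3-hydroxy-4-methylidenehexan-2-yl]-4-hydroxy-5-methoxyphenyl}propanoate (carbinol epimers)
Conditions: CrCl2 (4 equiv), NiCl2 (2 mol %), DMF, rt
Reagents that add atoms: none
Why: Nozaki–Hiyama–Kishi coupling of the alkenyl bromide with the aldehyde released from the lactol forms C2–C1' under non-basic conditions, so C3 is not epimerised. The carbinol configuration is irrelevant because it is erased in step 11.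

**Step 10**
Reactants: 14
Product: 15, the phenyl acetate / allylic acetate of 14 (diacetate)
Conditions: Ac2O, pyridine, DMAP (cat.), CH2Cl2, rt
Reagents that add atoms: acetic anhydride, CC(=O)OC(C)=O
Why: Exhaustive acetylation turns the allylic alcohol into a leaving group for Pd and temporarily masks the phenol.

**Step 11**
Reactants: 15
Product: 16, methyl 3-[(2S,3R)-3-(tert-butyldimethylsilyloxymethyl)-2-{4-[(4R,5S)-2,2-dimethyl-5-vinyl-1,3-dioxolan-4-yl]but-1-en-2-yl}-7-methoxy-2,3-dihydro-1-benzofuran-5-yl]propanoate
Conditions: K2CO3, MeOH–THF, 0 °C (aryl acetate cleavage); then Pd(PPh3)4 (5 mol %), rt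
Reagents that add atoms: none
Why: Intramolecular Tsuji–Trost O-allylation. The π-allyl has a CH2 terminus, so both carbinol epimers converge by π–σ–π exchange. The phenoxide closes 5-exo at C2 anti to the C3 substituent, and reversible ionisation of the allyl aryl ether funnels material to the more stable trans (2S,3R) ring.

**Step 12**
Reactants: 16
Product: 17, methyl 3-[(2S,3R)-3-(tert-butyldimethylsilyloxymethyl)-2-[(3aS,7aR)-2,2-dimethyl-3a,6,7,7a-tetrahydro-1,3-benzodioxol-5-yl]-7-methoxy-2,3-dihydro-1-benzofuran-5-yl]propanoate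
Conditions: Grubbs II (5 mol %), CH2Cl2, 40 °C
Reagents that add atoms: none
Why: Ring-closing metathesis of the 1,1-disubstituted and monosubstituted alkenes gives the six-membered trisubstituted C1'=C2' alkene with loss of ethylene; no stereocentre is touched.

**Step 13**
Reactants: 17
Product: 18, 3-[(2S,3R)-3-(tert-butyldimethylsilyloxymethyl)-2-[(3aS,7aR)-2,2-dimethyl-3a,6,7,7a-tetrahydro-1,3-benzodioxol-5-yl]-7-methoxy-2,3-dihydro-1-benzofuran-5-yl]propan-1-ol
Conditions: LiAlH4, THF, 0 °C
Reagents that add atoms: none
Why: Hydride reduction of the methyl ester gives the 3-hydroxypropyl chain; the allyl aryl ether, acetonide and silyl ether are inert.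

**Step 14**
Reactants: 18
Product: 19, target
Conditions: 1 M aq. HCl, MeOH, rt (or AcOH/THF/H2O, 40 °C)
Reagents that add atoms: none
Why: Mild acid hydrolysis removes the cis-acetonide and the primary TBS ether together; conditions are kept mild to avoid ionising the allylic C2–O and C3'–OH bonds.

## Compound list

1 | methyl 3-(4-hydroxy-3-methoxyphenyl)propanoate | COC(=O)CCc1ccc(O)c(OC)c1 | starting material
2 | (R)-but-3-en-2-ol | C[C@@H](O)C=C | starting material
3 | methyl 3-{4-[(2S)-but-3-en-2-yloxy]-3-methoxyphenyl}propanoate | COC(=O)CCc1ccc(O[C@@H](C)C=C)c(OC)c1 | intermediate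
4 | allyl tert-butyldimethylsilyl ether | C=CCO[Si](C)(C)C(C)(C)C | starting material
5 | (2S,3E)-aryl ether from cross-metathesis | COC(=O)CCc1ccc(O[C@@H](C)/C=C/CO[Si](C)(C)C(C)(C)C)c(OC)c1 | intermediate
6 | Claisen phenol, (2R,3E)-1-(TBSO)pent-3-en-2-yl side chain | C/C=C/[C@@H](CO[Si](C)(C)C(C)(C)C)c1cc(CCC(=O)OC)cc(OC)c1O | intermediate
7 | (3R)-2-hydroxy-2,3-dihydrobenzofuran lactol | COC(=O)CCc1cc(OC)c2OC(O)[C@@H](CO[Si](C)(C)C(C)(C)C)c2c1 | intermediate
8 | 2,3-O-isopropylidene-D-erythronolactone | CC1(C)O[C@@H]2COC(=O)[C@@H]2O1 | starting material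
9 | 2,3-O-isopropylidene-D-erythrose | CC1(C)O[C@@H]2COC(O)[C@@H]2O1 | intermediate
10 | [(4R,5S)-2,2-dimethyl-5-vinyl-1,3-dioxolan-4-yl]methanol | C=C[C@@H]1OC(C)(C)O[C@@H]1CO | intermediate
11 | (4S,5S)-4-(iodomethyl)-2,2-dimethyl-5-vinyl-1,3-dioxolane | C=C[C@@H]1OC(C)(C)O[C@@H]1CI | intermediate
12 | 2,3-dibromopropene | C=C(Br)CBr | starting material
13 | (4R,5S)-4-(3-bromobut-3-en-1-yl)-2,2-dimethyl-5-vinyl-1,3-dioxolane | C=C[C@@H]1OC(C)(C)O[C@@H]1CCC(Br)=C | intermediate
14 | Ni/Cr coupling adduct (phenol, allylic alcohol epimers) | COC(=O)CCc1cc(OC)c(O)c(c1)[C@H](CO[Si](C)(C)C(C)(C)C)C(O)C(=C)CC[C@H]2OC(C)(C)O[C@H]2C=C | intermediate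
15 | diacetate of 14 | COC(=O)CCc1cc(OC)c(OC(C)=O)c(c1)[C@H](CO[Si](C)(C)C(C)(C)C)C(OC(C)=O)C(=C)CC[C@H]2OC(C)(C)O[C@H]2C=C | intermediate
16 | (2S,3R)-dihydrobenzofuran diene | COC(=O)CCc1cc(OC)c2O[C@H](C(=C)CC[C@H]3OC(C)(C)O[C@H]3C=C)[C@@H](CO[Si](C)(C)C(C)(C)C)c2c1 | intermediate
17 | ring-closed ester (acetonide, TBS) | COC(=O)CCc1cc(OC)c2O[C@H](C3=C[C@@H]4OC(C)(C)O[C@@H]4CC3)[C@@H](CO[Si](C)(C)C(C)(C)C)c2c1 | intermediate
18 | primary alcohol (acetonide, TBS) | OCCCc1cc(OC)c2O[C@H](C3=C[C@@H]4OC(C)(C)O[C@@H]4CC3)[C@@H](CO[Si](C)(C)C(C)(C)C)c2c1 | intermediate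
19 | target | COc1cc(CCCO)cc2c1O[C@H](C1=C[C@H](O)[C@H](O)CC1)[C@H]2CO | target

## Step count

- Total steps: 14
- Longest linear sequence: 10 (steps 1–4 then 9–14; the sugar branch, steps 5–8 then 9–14, is the same length)

## Three steps most likely to fail, with fallbacks

1. **Step 8 (radical 2-bromoallylation).** Chain efficiency with an allyl bromide acceptor may be poor. Fallback: go ionic instead. Alkylate lithiated acetone N,N-dimethylhydrazone with iodide 11, hydrolyse to the methyl ketone, form the kinetic enol triflate (KHMDS, PhNTf2), and use that alkenyl triflate in step 9.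

2. **Step 9 (Ni/Cr coupling on a lactol with a free phenol and a 1,1-disubstituted alkenyl bromide).** The coupling may be sluggish or the organochromium may be protonated. Fallback: silylate the phenol of 6 before ozonolysis so the free aldehyde is obtained, add the alkenyllithium/CeCl3 reagent made from 13 at −78 °C, then cleave the aryl silyl ether selectively before ring closure.

3. **Step 11 (deacetylative Pd cyclisation and its trans selectivity).** Methanol could intercept the π-allyl, or the trans:cis ratio could be modest. Fallback: close the ring stereospecifically instead. Run the metathesis on 14 first, separate the carbinol epimers, and cyclise the syn epimer by intramolecular Mitsunobu etherification (inversion gives trans). Convert the anti epimer by Mitsunobu inversion of the carbinol beforehand.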